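**Retrosynthetic overview**

1. Numbering runs from the lactone carbonyl (C1) to the terminal methyl (C26). The plan rests on C4–C5–C6 (ring CH2, ring carbinol carbon of the dihydropyranone, first side-chain CH2) being the three carbons of (R)-epichlorohydrin, with C7 as a dithiane (acyl-anion) carbon on one side and C1–C3 as a propiolate on the other.
2. Target ⇐ acetonide removal ⇐ lactonisation (O on C5 to C1) of a Z-enoate ⇐ cis semi-hydrogenation of the C2≡C3 ynoate ⇐ C5-hydroxyl-directed syn reduction of the C7 ketone ⇐ dithiane hydrolysis.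
3. Key disconnections C6–C7 and C3–C4: dithiane 9, (R)-epichlorohydrin and lithiated ethyl propiolate joined in one flask.
4. Dithiane 9 ⇐ acetonide of the diol from 2-lithio-1,3-dithiane and a syn-epoxy alcohol (C7–C8) ⇐ iodocarbonate cyclisation (sets C9) ⇐ asymmetric allylation of hexadecanal (sets C11).
5. Ring order: the only ring of the target, the 5,6-dihydropyran-2-one, closes in step 10; the dithiane, acetonide and oxirane rings are temporary.

Key step: step 7

Remark: the target is read as (6S)-6-[(2R,4R,6R)-2,4,6-trihydroxyhenicosyl]-5,6-dihydro-2H-pyran-2-one, with all four C–O bonds syn in the zigzag drawing. The CIP labels at C5, C7 and C9 change between intermediates only because substituent priorities change; no centre is inverted once it is set.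

**Route**

Step 1
Reactants: 1 hexadecanal
Product: 2 (4R)-nonadec-1-en-4-ol
Conditions: allylSnBu3 (1.2 equiv), (S)-BINOL (10 mol%), Ti(OiPr)4 (10 mol%), 4 Å MS, CH2Cl2, −20 °C; sat. aq NaHCO3
Reagents that add atoms: allyltributylstannane, C=CC[Sn](CCCC)(CCCC)CCCC
Why: Keck asymmetric allylation, in which the (S)-BINOL titanium Lewis acid should direct the allylstannane to the Si face of the n-alkanal and so give the (R)-carbinol at C11.

Step 2
Reactants: 2 (4R)-nonadec-1-en-4-ol
Product: 3 tert-butyl (4R)-nonadec-1-en-4-yl carbonate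
Conditions: Boc2O, DMAP (cat.), MeCN, rt
Reagents that add atoms: di-tert-butyl dicarbonate, CC(C)(C)OC(=O)OC(=O)OC(C)(C)C
Why: DMAP-catalysed carbonate formation on a secondary alcohol is routine and leaves the terminal alkene and C11 untouched.

Step 3
Reactants: 3 tert-butyl (4R)-nonadec-1-en-4-yl carbonate
Product: 4 (4R,6R)-4-(iodomethyl)-6-pentadecyl-1,3-dioxan-2-one
Conditions: IBr, PhMe, −85 °C; aq Na2S2O3/NaHCO3
Reagents that add atoms: iodine monobromide, BrI
Why: Bartlett–Smith iodocarbonate cyclisation, in which the carbonate carbonyl oxygen attacks the iodonium-activated alkene 6-exo through a chair with both substituents equatorial, setting C9 syn to C11 while the tert-butyl group leaves as its bromide.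

Step 4
Reactants: 4 (4R,6R)-4-(iodomethyl)-6-pentadecyl-1,3-dioxan-2-one
Product: 5 (2R)-1-[(2R)-oxiran-2-yl]heptadecan-2-ol
Conditions: K2CO3 (3 equiv), MeOH, rt
Reagents that add atoms: none
Why: Carbonate methanolysis frees the C9 alkoxide, which displaces the neighbouring primary iodide (3-exo-tet Williamson closure) with retention at C9 because the C9–O bond is never broken.

Step 5
Reactants: 5 (2R)-1-[(2R)-oxiran-2-yl]heptadecan-2-ol, 6 1,3-dithiane
Product: 8 (2R,4R)-1-(1,3-dithian-2-yl)nonadecane-2,4-diol, via 2-lithio-1,3-dithiane 7 (not isolated)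
Conditions: 6 (3 equiv), n-BuLi (2.9 equiv), THF, −30 °C; then 5, −30 → 0 °C; sat. aq NH4Cl
Reagents that add atoms: none
Why: Corey–Seebach alkylation, in which the lithiodithiane opens the terminal epoxide by SN2 attack at its CH2 (C7–C8 bond), one equivalent being spent on the free hydroxyl and no stereocentre being touched.

Step 6
Reactants: 8 (2R,4R)-1-(1,3-dithian-2-yl)nonadecane-2,4-diol
Product: 9 2-{[(4R,6R)-2,2-dimethyl-6-pentadecyl-1,3-dioxan-4-yl]methyl}-1,3-dithiane
Conditions: Me2C(OMe)2, PPTS (cat.), CH2Cl2, rt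
Reagents that add atoms: 2,2-dimethoxypropane, COC(C)(C)OC
Why: Acid-catalysed transketalisation converts the syn-1,3-diol into its chair acetonide, and the dithioacetal is stable to PPTS.

Step 7
Reactants: 9 2-{[(4R,6R)-2,2-dimethyl-6-pentadecyl-1,3-dioxan-4-yl]methyl}-1,3-dithiane, 10 (R)-epichlorohydrin, 11 ethyl propiolate
Product: 16 ethyl (5S)-6-(2-{[(4R,6R)-2,2-dimethyl-6-pentadecyl-1,3-dioxan-4-yl]methyl}-1,3-dithian-2-yl)-5-hydroxyhex-2-ynoate, via lithiated dithiane 12 (not isolated), via lithium chloro alkoxide 13 (not isolated), via terminal epoxide 14 (not isolated), via lithium ethyl propiolate 15 (not isolated)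
Conditions: 9, n-BuLi (1.05 equiv), THF, −25 °C; add to 10 (1.5 equiv), THF, −78 °C → rt; recool to −78 °C; LiC≡CCO2Et [from 11 (4 equiv), n-BuLi, THF, −78 °C], then BF3·OEt2 (4 equiv), −78 °C; sat. aq NH4Cl
Reagents that add atoms: none
Why: Deprotonation of 9 at the dithiane C–H gives the sulfur-stabilised carbanion 12, which opens (R)-epichlorohydrin by SN2 attack at the unsubstituted epoxide carbon (C6–C7 bond); on warming, chloro alkoxide 13 displaces chloride (3-exo-tet, the only ring closure of the step) to give terminal epoxide 14, and this epoxide, activated by BF3, is opened at C4 by the weakly nucleophilic lithium alkynoate 15 (C3–C4 bond). The closest known reactions are the use of epichlorohydrin as a bis-electrophilic linchpin for lithiated dithianes and the Yamaguchi–Hirao opening of terminal epoxides by lithiated propiolates; each is established on these substrate classes, and only their telescoping in one flask is untried. No stereocentre is created: C5 comes from the reagent with its C–O bond intact, so the (R) centre of 10, 13 and 14 becomes (5S) in 16 purely through the change in substituent priorities. The step needs attack of 12 at the epoxide carbon and not at C–Cl, which decides the sense of C5, and only one alkylation per epichlorohydrin; both should hold because the epoxide carbon is the kinetically preferred site at −78 °C and because 13 does not close to 14 until the mixture is warmed, by which time 12 has been consumed by the excess of 10. BF3·OEt2 is added only after the basic carbanion is gone, and at −78 °C it should leave the acetonide and the dithiane alone while the alkynoate attacks the less hindered C4; the surplus of 15 also absorbs the leftover epichlorohydrin.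

Step 8
Reactants: 16 ethyl (5S)-6-(2-{[(4R,6R)-2,2-dimethyl-6-pentadecyl-1,3-dioxan-4-yl]methyl}-1,3-dithian-2-yl)-5-hydroxyhex-2-ynoate
Product: 17 ethyl (5S)-8-[(4R,6R)-2,2-dimethyl-6-pentadecyl-1,3-dioxan-4-yl]-5-hydroxy-7-oxooct-2-ynoate
Conditions: PhI(O2CCF3)2 (1.5 equiv), NaHCO3, MeCN/H2O (9:1), 0 °C
Reagents that add atoms: water, O
Why: Oxidative dithiane hydrolysis with a hypervalent iodine reagent, in which sulfur is oxidised and water adds to the thionium ion, is fast on hindered dithianes, releases no free thiol that could add to the ynoate, and is buffered so that the acetonide survives.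

Step 9
Reactants: 17 ethyl (5S)-8-[(4R,6R)-2,2-dimethyl-6-pentadecyl-1,3-dioxan-4-yl]-5-hydroxy-7-oxooct-2-ynoate
Product: 18 ethyl (5S,7S)-8-[(4S,6R)-2,2-dimethyl-6-pentadecyl-1,3-dioxan-4-yl]-5,7-dihydroxyoct-2-ynoate
Conditions: Et2BOMe (1.1 equiv), THF/MeOH (4:1), −78 °C; NaBH4 (1.1 equiv), −78 °C; AcOH quench, MeOH co-evaporation
Reagents that add atoms: none
Why: Narasaka–Prasad reduction, in which Et2BOMe ties the C5 hydroxyl and the C7 ketone into a six-membered boron chelate and external hydride adds axially to give the 5,7-syn diol, while the ynoate should survive borohydride at −78 °C.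

Step 10
Reactants: 18 ethyl (5S,7S)-8-[(4S,6R)-2,2-dimethyl-6-pentadecyl-1,3-dioxan-4-yl]-5,7-dihydroxyoct-2-ynoate
Product: 20 (6S)-6-{(2R)-3-[(4S,6R)-2,2-dimethyl-6-pentadecyl-1,3-dioxan-4-yl]-2-hydroxypropyl}-5,6-dihydro-2H-pyran-2-one, via Z-dihydroxy enoate 19 (not isolated)
Conditions: H2 (1 atm), Pd/CaCO3 poisoned with Pb(OAc)2, quinoline, EtOAc, rt; filter; PPTS (cat.), PhMe, 50 °C
Reagents that add atoms: none
Why: Syn addition of H2 on the poisoned palladium surface stops at the Z-enoate, whose cis geometry brings the ester next to the C5 hydroxyl so that acid-catalysed lactonisation closes the six-membered ring, the C7 hydroxyl being unable to compete because it would need an eight-membered ring.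

Step 11
Reactants: 20 (6S)-6-{(2R)-3-[(4S,6R)-2,2-dimethyl-6-pentadecyl-1,3-dioxan-4-yl]-2-hydroxypropyl}-5,6-dihydro-2H-pyran-2-one
Product: 21 (6S)-6-[(2R,4R,6R)-2,4,6-trihydroxyhenicosyl]-5,6-dihydro-2H-pyran-2-one
Conditions: AcOH/H2O/THF (3:1:1), 45 °C
Reagents that add atoms: none
Why: Acid-catalysed acetal hydrolysis under mild aqueous acetic acid should leave the unsaturated lactone alone, erases any acetonide shift onto the C7 hydroxyl from step 10, and avoids base, under which the C7 hydroxyl could add to C3 (oxa-Michael).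

**Compound list**

1 | hexadecanal | CCCCCCCCCCCCCCCC=O | starting material
2 | (4R)-nonadec-1-en-4-ol | CCCCCCCCCCCCCCC[C@@H](O)CC=C | intermediate
3 | tert-butyl (4R)-nonadec-1-en-4-yl carbonate | CCCCCCCCCCCCCCC[C@H](CC=C)OC(=O)OC(C)(C)C | intermediate
4 | (4R,6R)-4-(iodomethyl)-6-pentadecyl-1,3-dioxan-2-one | CCCCCCCCCCCCCCC[C@@H]1C[C@H](CI)OC(=O)O1 | intermediate
5 | (2R)-1-[(2R)-oxiran-2-yl]heptadecan-2-ol | CCCCCCCCCCCCCCC[C@@H](O)C[C@@H]1CO1 | intermediate
6 | 1,3-dithiane | C1CSCSC1 | starting material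
7 | 2-lithio-1,3-dithiane | [Li]C1SCCCS1 | intermediate
8 | (2R,4R)-1-(1,3-dithian-2-yl)nonadecane-2,4-diol | CCCCCCCCCCCCCCC[C@@H](O)C[C@@H](O)CC1SCCCS1 | intermediate
9 | 2-{[(4R,6R)-2,2-dimethyl-6-pentadecyl-1,3-dioxan-4-yl]methyl}-1,3-dithiane | CCCCCCCCCCCCCCC[C@@H]1C[C@H](CC2SCCCS2)OC(C)(C)O1 | intermediate
10 | (R)-epichlorohydrin, (2R)-2-(chloromethyl)oxirane | ClC[C@H]1CO1 | starting material
11 | ethyl propiolate | C#CC(=O)OCC | starting material
12 | 2-lithio-2-{[(4R,6R)-2,2-dimethyl-6-pentadecyl-1,3-dioxan-4-yl]methyl}-1,3-dithiane | CCCCCCCCCCCCCCC[C@@H]1C[C@H](CC2([Li])SCCCS2)OC(C)(C)O1 | intermediate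
13 | lithium (2R)-1-chloro-3-(2-{[(4R,6R)-2,2-dimethyl-6-pentadecyl-1,3-dioxan-4-yl]methyl}-1,3-dithian-2-yl)propan-2-olate | CCCCCCCCCCCCCCC[C@@H]1C[C@H](CC2(C[C@H](CCl)O[Li])SCCCS2)OC(C)(C)O1 | intermediate
14 | 2-{[(4R,6R)-2,2-dimethyl-6-pentadecyl-1,3-dioxan-4-yl]methyl}-2-{[(2R)-oxiran-2-yl]methyl}-1,3-dithiane | CCCCCCCCCCCCCCC[C@@H]1C[C@H](CC2(C[C@@H]3CO3)SCCCS2)OC(C)(C)O1 | intermediate
15 | ethyl 3-lithioprop-2-ynoate | [Li]C#CC(=O)OCC | intermediate
16 | ethyl (5S)-6-(2-{[(4R,6R)-2,2-dimethyl-6-pentadecyl-1,3-dioxan-4-yl]methyl}-1,3-dithian-2-yl)-5-hydroxyhex-2-ynoate | CCCCCCCCCCCCCCC[C@@H]1C[C@H](CC2(C[C@@H](O)CC#CC(=O)OCC)SCCCS2)OC(C)(C)O1 | intermediate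
17 | ethyl (5S)-8-[(4R,6R)-2,2-dimethyl-6-pentadecyl-1,3-dioxan-4-yl]-5-hydroxy-7-oxooct-2-ynoate | CCCCCCCCCCCCCCC[C@@H]1C[C@H](CC(=O)C[C@@H](O)CC#CC(=O)OCC)OC(C)(C)O1 | intermediate
18 | ethyl (5S,7S)-8-[(4S,6R)-2,2-dimethyl-6-pentadecyl-1,3-dioxan-4-yl]-5,7-dihydroxyoct-2-ynoate | CCCCCCCCCCCCCCC[C@@H]1C[C@H](C[C@@H](O)C[C@@H](O)CC#CC(=O)OCC)OC(C)(C)O1 | intermediate
19 | ethyl (2Z,5S,7S)-8-[(4S,6R)-2,2-dimethyl-6-pentadecyl-1,3-dioxan-4-yl]-5,7-dihydroxyoct-2-enoate | CCCCCCCCCCCCCCC[C@@H]1C[C@H](C[C@@H](O)C[C@@H](O)C/C=C\C(=O)OCC)OC(C)(C)O1 | intermediate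
20 | (6S)-6-{(2R)-3-[(4S,6R)-2,2-dimethyl-6-pentadecyl-1,3-dioxan-4-yl]-2-hydroxypropyl}-5,6-dihydro-2H-pyran-2-one | CCCCCCCCCCCCCCC[C@@H]1C[C@H](C[C@@H](O)C[C@@H]2CC=CC(=O)O2)OC(C)(C)O1 | intermediate
21 | (6S)-6-[(2R,4R,6R)-2,4,6-trihydroxyhenicosyl]-5,6-dihydro-2H-pyran-2-one | CCCCCCCCCCCCCCC[C@@H](O)C[C@@H](O)C[C@@H](O)C[C@@H]1CC=CC(=O)O1 | target

**Totals**

Total step count: 11. Longest linear sequence: 11 steps, from hexadecanal 1 to target 21; compounds 6, 10 and 11 are bought.

**Steps most likely to fail**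

Step 7. Several processes can spoil the one-pot coupling:
- Carbanion 12 may alkylate epoxide 14 as soon as it forms, giving double alkylation.
- Some direct displacement at C–Cl would erode the configuration at C5.
- The leftover epichlorohydrin and the lithium salts compete for the alkynoate and for BF3.
- The lithium propiolate decomposes if the flask warms above about −70 °C.

The fallback sets out from 9 and comes back at 16. Only the first half is run (12 added to excess 10, −78 °C → rt), and terminal epoxide 14 is isolated by chromatography, free of salts and of epichlorohydrin. It is then opened without any Lewis acid by the dianion of propiolic acid (propiolic acid, 2 equiv n-BuLi, THF/HMPA, −40 → 0 °C) to give (5S)-6-(2-{[(4R,6R)-2,2-dimethyl-6-pentadecyl-1,3-dioxan-4-yl]methyl}-1,3-dithian-2-yl)-5-hydroxyhex-2-ynoic acid F1. Alkylation of its carboxylate with EtI and KHCO3 in DMF returns 16.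

Step 9. Borohydride may add in conjugate fashion to the electron-poor ynoate, and incomplete boron chelation would lower the facial selectivity at C7. The fallback sets out from 17 and comes back at 19, and it changes the order so that no ynoate is present during the reduction. Ketone 17 is first semi-hydrogenated (H2, Pd/CaCO3 poisoned with Pb(OAc)2, quinoline, EtOAc, no acid) to ethyl (2Z,5S)-8-[(4R,6R)-2,2-dimethyl-6-pentadecyl-1,3-dioxan-4-yl]-5-hydroxy-7-oxooct-2-enoate F2. This is kept cold and neutral so that it neither lactonises nor eliminates, and is reduced at once with Et2BOMe and NaBH4 at −78 °C; an enoate is inert to these conditions. The product is Z-dihydroxy enoate 19, which is lactonised with PPTS as in step 10.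

Step 10. Sulfur traces from step 8 may stall the poisoned catalyst, and forcing the hydrogenation may lead to over-reduction of the enoate. The fallback sets out from 18 and comes back at 20; it accepts full saturation and reintroduces the double bond.
- Hydrogenation over Pd/C in EtOAc gives ethyl (5S,7S)-8-[(4S,6R)-2,2-dimethyl-6-pentadecyl-1,3-dioxan-4-yl]-5,7-dihydroxyoctanoate F3.
- PPTS in toluene lactonises it to (6S)-6-{(2R)-3-[(4S,6R)-2,2-dimethyl-6-pentadecyl-1,3-dioxan-4-yl]-2-hydroxypropyl}oxan-2-one F4.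
- LiN(iPr)2 (2.2 equiv, THF, −78 °C) followed by PhSeBr gives (6S)-6-{(2R)-3-[(4S,6R)-2,2-dimethyl-6-pentadecyl-1,3-dioxan-4-yl]-2-hydroxypropyl}-3-(phenylselanyl)oxan-2-one F5 as a mixture of C3 epimers.
- Oxidation with H2O2 (CH2Cl2, pyridine, 0 °C) and selenoxide syn-elimination towards the ring CH2 gives 20.

**Further compounds**

F1 | step 7 | (5S)-6-(2-{[(4R,6R)-2,2-dimethyl-6-pentadecyl-1,3-dioxan-4-yl]methyl}-1,3-dithian-2-yl)-5-hydroxyhex-2-ynoic acid | CCCCCCCCCCCCCCC[C@@H]1C[C@H](CC2(C[C@@H](O)CC#CC(=O)O)SCCCS2)OC(C)(C)O1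
F2 | step 9 | ethyl (2Z,5S)-8-[(4R,6R)-2,2-dimethyl-6-pentadecyl-1,3-dioxan-4-yl]-5-hydroxy-7-oxooct-2-enoate | CCCCCCCCCCCCCCC[C@@H]1C[C@H](CC(=O)C[C@@H](O)C/C=C\C(=O)OCC)OC(C)(C)O1
F3 | step 10 | ethyl (5S,7S)-8-[(4S,6R)-2,2-dimethyl-6-pentadecyl-1,3-dioxan-4-yl]-5,7-dihydroxyoctanoate | CCCCCCCCCCCCCCC[C@@H]1C[C@H](C[C@@H](O)C[C@@H](O)CCCC(=O)OCC)OC(C)(C)O1
F4 | step 10 | (6S)-6-{(2R)-3-[(4S,6R)-2,2-dimethyl-6-pentadecyl-1,3-dioxan-4-yl]-2-hydroxypropyl}oxan-2-one | CCCCCCCCCCCCCCC[C@@H]1C[C@H](C[C@@H](O)C[C@@H]2CCCC(=O)O2)OC(C)(C)O1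
F5 | step 10 | (6S)-6-{(2R)-3-[(4S,6R)-2,2-dimethyl-6-pentadecyl-1,3-dioxan-4-yl]-2-hydroxypropyl}-3-(phenylselanyl)oxan-2-one | CCCCCCCCCCCCCCC[C@@H]1C[C@H](C[C@@H](O)C[C@@H]2CCC([Se]c3ccccc3)C(=O)O2)OC(C)(C)O1
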